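70.0% of the substrate charged is as much target as this flask can hold if each target takes up one coupling partner; I call this ratio of the two charges the partner ceiling, and it makes the coupling partner the limiting reagent for target.

the same everywhere: substrate 0.30 M; second catalyst 0.30 mM; precatalyst 8.7 mM
- north: coupling partner 0.21 M; temperature 40 °C; the very flask that is asked about, followed so far
- north-west: coupling partner 0.21 M; temperature 46 °C; run made earlier
- flask: coupling partner 0.210 M; temperature 40 °C; time 1.5 h

- north (time / min: target / %): 10.0: 26.2; 20.0: 41.2; 30.0: 49.8; 40.0: 55.0; 50.0: 58.4; 60.0: 60.2; 80.0: 63.2
- north-west (time / min: target / %): 10.0: 34.2; 20.0: 48.7; 30.0: 55.6; 40.0: 59.8; 50.0: 62.4; 60.0: 63.9; 80.0: 65.0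

(scatter of a reading: 0.3 percentage points)

- delta: at 1.5 h add coupling partner, 100% of the amount charged, then wait 50 min
- beta: at 1.5 h raise the temperature by 20 K, then wait 50 min
- gamma: at 1.5 h add second catalyst, 100% of the amount charged, then wait 50 min
- theta: change nothing and wait 50 min more
- epsilon: at 1.5 h take out 90% of the target then present, then wait 50 min

- target, in percent of the substrate first charged, at 1.5 h
- the remedy with the largest gain of target, or "none" below 2 percentage points (delta / beta / gamma / theta / epsilon / none)
- target present, with what was taken out counted in, in percent of the substrate first charged, after delta
- target present, with what was taken out counted in, in percent of the substrate first charged, after gamma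

- target that was removed still counts
- the analysis behind the earlier runs scatters by 0.3 percentage points, standard deviation
- "the catalyst" is free catalyst with its forms; second catalyst is a second catalyst
- additions bring no volume worth counting

Call the ceiling less the target the room, and turn the settings one by one. Time first: in the north run the room shrank from 9.8 percentage points at 60.0 min to 6.8 points at 80.0 min, so by these two readings it keeps 69.4% over that stretch. Carrying this on, I expect 64.3% at 1.5 h, with 5.7 points of room, and waiting 50 min more brings about 67.7%. Heat leaves the ceiling where it stands, and the last reading of the warmer north-west run, at 80.0 min, is 65.0%, lower than the ceiling. Second catalyst leaves it too, so I put gamma near that waiting figure. Taking out target touches neither charge, and what is removed still counts, so epsilon should match waiting. Adding the partner charge again lifts the ratio to 140%, past the whole substrate, so the room becomes 36 points, more than before. By its reading at 50.0 min the north run had kept 16.6% of its first room; the same share of this room gives me 94.1% after delta.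

The forecast gives 64.3% (63.6% to 65%) for now, delta as the remedy, 85% (76% to 93%) after delta, lower than mine, and 67% (65.5% to 69%) after gamma, on the ground that “The stall is mostly partner exhaustion”.

The flask gives 64.1% at 1.5 h. Delta gains 30 points and reaches 94.2%, far more than beta with 3 points, gamma with 2.9 points (reaching 67.0%), theta with 2.2 points and epsilon with 2.2 points.

    coupling partner + second catalyst + intermediate → second catalyst + target (k = 12.9 /M²/s, Ea = 49.0 kJ/mol)
    substrate + free catalyst → free catalyst + intermediate (k = 8.38 /M/s, Ea = 57.0 kJ/mol)
    coupling partner + precatalyst → free catalyst + spent reagent (k = 0.0101 /M/s, Ea = 77.0 kJ/mol)
    (constants at 40 °C)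

The falling level of coupling partner is the main reason this flask stands at 64.1% at 1.5 h: with that level held up, the same run gives 98.6%, which accounts for 96% of what is missing, and the flask stands 5.9 points under its ceiling of 70.0%. A neighbour flask charged with 0.433 equiv of coupling partner has a ceiling of 43.3%, and at 90.0 min it holds 40.5% of target, with 59.5% of the substrate standing as intermediate.

The numbers in the tables stem from a simulated flask for substances that don't exist.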